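**Retrosynthetic overview**
- Both the C1–C2 bond of the acyl chain and the acyl C–O bond are cut at once, giving 1-nonadecene (1), carbon monoxide and 2-phenylethanol (2).
- The forward reaction is a three-component, linear-selective palladium-catalysed hydroalkoxycarbonylation that gives the target (3) in one step.
- The disconnection avoided is the usual one, esterification of icosanoic acid (or its chloride) with 2-phenylethanol.
- No ring is formed: the benzene ring arrives intact in 2.

Assumption: the target is achiral, so there is no enantiomer to control, and because the committed route is a single step, the risk ranking at the end names that one step only.

**Step 1**
Reactants: 1 1-nonadecene (nonadec-1-ene); 2 2-phenylethanol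
Product: 3 2-phenylethyl icosanoate (phenethyl icosanoate)
Conditions: Pd(OAc)2 (1 mol %), 1,2-bis(di-tert-butylphosphinomethyl)benzene (4 mol %), MeSO3H (10 mol %), CO (30 bar), 2 (3 equiv), toluene, 100 °C, 20 h; silica plug (hexanes/EtOAc 98:2), recrystallisation from EtOH
Reagents that add atoms: carbon monoxide, [C-]#[O+]
Why: Linear-selective palladium-hydride hydroalkoxycarbonylation (hydroesterification) of a terminal alkene: the cationic Pd–H species with the bulky wide-bite-angle diphosphine inserts the alkene, carbonylates only the unhindered terminal carbon (also after any chain-walking), and the acyl–palladium is cleaved by the primary alcohol 2, so the C19 alkene, CO and the alcohol add together with no co-product to give the straight-chain C20 ester (expected about 95:5 or better linear:branched, the branched ester being removed on crystallisation); no stereocenter is formed, and the ester and arene are inert to the conditions.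

**Compound list**
1 | 1-nonadecene (nonadec-1-ene) | CCCCCCCCCCCCCCCCCC=C | starting material
2 | 2-phenylethanol | OCCc1ccccc1 | starting material
3 | 2-phenylethyl icosanoate (phenethyl icosanoate) | CCCCCCCCCCCCCCCCCCCC(=O)OCCc1ccccc1 | target

**Totals**
Total step count: 1
Longest linear sequence: 1

**Steps most likely to fail**
The route has one step, so step 1 is the only entry.

Step 1 risks: the acyl–palladium may be cleaved too slowly by 2-phenylethanol, which is bulkier and far more dilute than the neat methanol normally used, so the reaction stalls with isomerised internal nonadecenes and palladium black. The acid co-catalyst at 100 °C may also consume 2, as bis(2-phenylethyl) ether or as styrene that is itself carbonylated.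

Fallback for step 1: the fallback sets out from compound 1 and separates the carbonylation from the introduction of the phenethyl group. Compound 1 is methoxycarbonylated in the solvent-methanol form of the reaction (Pd(OAc)2, the same diphosphine, MeSO3H, CO 30 bar, MeOH, 80 °C), where methanol is the reagent that adds atoms (CO), to give methyl icosanoate F1. Molten F1 is then transesterified with 2 (1.5 equiv) over immobilised Candida antarctica lipase B without solvent at 70 °C and about 20 mbar, with methanol distilling out to drive the equilibrium. This neutral ester exchange avoids acid contact with 2 and comes back to the route at compound 3.

**Further compounds**
F1 | step 1 | methyl icosanoate | CCCCCCCCCCCCCCCCCCCC(=O)OC
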